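**Retrosynthetic overview**
1. Target 20 ⇒ acetylation of ketol 19 ⇒ ketohydroxylation of the 1(10)-alkene of 18 (C10–O, C1=O) ⇒ conjugate hydroacetoxylation of the α-methylene lactone 17 (new step; C13–O bond, C11 centre) ⇒ tigloylation of 16.
2. 16 ⇒ CrCl2-mediated intramolecular allylation/lactonisation of epoxy aldehyde–allylic bromide 13 (C6–C7 bond).
3. 13 ⇒ Baylis–Hillman reaction and SN2′ bromination of α-silyloxy aldehyde 9 (C7–C11).
4. 9 ⇒ SAMP-hydrazone alkylation (C8–C9, sets C8) with allylic bromide 4; 4 ⇒ nerol by Sharpless epoxidation (C4, C5) and SeO2 oxidation.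
5. Ring order: oxirane (ring C, step 1), then the ten-membered carbocycle (ring A) and the γ-lactone (ring B) together in step 10.

Assumption: germacrane numbering is used (ring C1–C10, C11–C13 on C7, C14 on C10, C15 on C4), and the SMILES is read literally as (4R,5S,6S,7R,8S,10R,11R), i.e. cis-4α,5α-epoxide, 6α,12-trans-lactone, 8α-tiglate, 10α-acetate, 11βH.

**Route**

Step 1
Reactants: 1 nerol
Product: 2 (2S,3R)-2,3-epoxynerol
Conditions: Ti(OiPr)4 (10 mol%), L-(+)-diethyl tartrate (12 mol%), t-BuOOH, 4 Å sieves, CH2Cl2, −20 °C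
Reagents that add atoms: tert-butyl hydroperoxide CC(C)(C)OO
Why: Sharpless asymmetric epoxidation, in which the titanium tartrate binds the allylic alcohol and delivers oxygen to one face of the Z-2,3-alkene only (the remote alkene is untouched), setting C4 (R) and C5 (S) of the cis-epoxide.

Step 2
Reactants: 2 (2S,3R)-2,3-epoxynerol
Product: 3 (E)-epoxy diol (C9 hydroxylated)
Conditions: SeO2 (0.3 equiv), t-BuOOH (3 equiv), CH2Cl2, rt
Reagents that add atoms: tert-butyl hydroperoxide CC(C)(C)OO (oxygen passed on through catalytic SeO2)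
Why: SeO2 allylic oxidation (ene reaction then [2,3]-sigmatropic shift) of the only alkene is selective for the E-methyl group of the gem-dimethyl terminus, which fixes the 1(10)E geometry; no stereocentre is formed.

Step 3
Reactants: 3 (E)-epoxy diol
Product: 4 epoxy allylic bromide (C9–Br, free C6–OH)
Conditions: NBS (2.2 equiv), Me2S (2.5 equiv), CH2Cl2, −20 → 0 °C
Reagents that add atoms: N-bromosuccinimide BrN1C(=O)CCC1=O
Why: Corey–Kim halogenation, in which only the allylic alkoxysulfonium is displaced by bromide (SN2) while the non-allylic epoxy carbinol forms an alkoxysulfonium that reverts on aqueous work-up; the neutral conditions spare the epoxide.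

Step 4
Reactants: 5 SAMP [(S)-1-amino-2-(methoxymethyl)pyrrolidine]; 6 (tert-butyldimethylsilyloxy)acetaldehyde
Product: 7 SAMP hydrazone of 6
Conditions: CH2Cl2, MgSO4, 0 °C → rt
Reagents that add atoms: none
Why: Hydrazone condensation installs the Enders auxiliary; no stereocentre is formed.

Step 5
Reactants: 7 SAMP hydrazone; 4 epoxy allylic bromide
Product: 8 C8-alkylated SAMP hydrazone
Conditions: 7 (2.2 equiv), LiN(iPr)2 (2.2 equiv), THF, 0 °C; then 4, −100 → −78 °C; H2O quench
Reagents that add atoms: none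
Why: Enders SAMP-hydrazone alkylation, in which the chelated lithium azaenolate is alkylated by the primary allylic bromide (SN2) on the face away from the methoxymethylpyrrolidine, giving (S) at C8 by the Enders rule (O > C7 > C9); the first equivalent of azaenolate only deprotonates the free hydroxyl, whose lithium alkoxide is inert at −100 °C.

Step 6
Reactants: 8 C8-alkylated SAMP hydrazone
Product: 9 (S)-α-silyloxy aldehyde
Conditions: CuCl2 (aq.), THF, pH 7 phosphate buffer, 0 °C → rt
Reagents that add atoms: water O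
Why: Copper-assisted hydrolytic cleavage of the hydrazone at neutral pH frees the aldehyde without ozone or strong acid, so the alkene, epoxide, silyl ether and the C8 centre survive.

Step 7
Reactants: 9 (S)-α-silyloxy aldehyde; 10 methyl acrylate
Product: 11 Baylis–Hillman adduct (C7 epimers)
Conditions: methyl acrylate (excess), 3-hydroxyquinuclidine (20 mol%), rt, 48 h
Reagents that add atoms: none
Why: Morita–Baylis–Hillman reaction of the activated α-silyloxy aldehyde attaches C11–C13 to C7; the new carbinol centre is a mixture that is erased in step 8.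

Step 8
Reactants: 11 Baylis–Hillman adduct
Product: 12 (Z)-2-(bromomethyl)enoate
Conditions: NBS (2.5 equiv), Me2S (3 equiv), CH2Cl2, −20 → 0 °C
Reagents that add atoms: N-bromosuccinimide BrN1C(=O)CCC1=O
Why: Corey–Kim activation followed by SN2′ attack of bromide on the Baylis–Hillman alkoxysulfonium gives the favoured (Z)-2-(bromomethyl)enoate, and the non-allylic primary alcohol is not substituted.

Step 9
Reactants: 12 (Z)-2-(bromomethyl)enoate
Product: 13 epoxy aldehyde allylic bromide
Conditions: Dess–Martin periodinane, pyridine, CH2Cl2, 0 °C → rt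
Reagents that add atoms: none
Why: Dess–Martin oxidation converts the primary epoxy carbinol into the α,β-epoxy aldehyde under buffered, non-epimerising conditions; no new stereocentre.

Step 10
Reactants: 13 epoxy aldehyde allylic bromide
Product: 16 4α,5α-epoxy-8α-hydroxygermacra-1(10)E,11(13)-dien-12,6α-olide, via seco hydroxy ester 14 (not isolated), via silyl ether lactone 15 (not isolated)
Conditions: CrCl2 (8 equiv), THF, rt, 13 added by syringe pump (final 2 mM); aqueous work-up; then HF·pyridine, pyridine/THF, 0 °C → rt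
Reagents that add atoms: none
Why: Intramolecular Nozaki–Hiyama (chromium Barbier) allylation closes ring A through C6–C7 with allylic transposition and the chromium alkoxide lactonises onto the methyl ester (ring B); C6 is set by Felkin–Anh attack anti to the C5–O bond of the epoxy aldehyde and C7 by attack anti to the C8–OSi bond in the A(1,3)-minimised conformer of the Z-allyl unit, both preferences converging on the 6α,12-trans-lactone, while the silyl ether (a poor leaving group) prevents 1,4-elimination of the allylmetal and HF·pyridine then frees the C8 hydroxyl.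

Step 11
Reactants: 16 8α-hydroxy lactone
Product: 17 8α-tigloyloxy α-methylene lactone
Conditions: tigloyl chloride, Et3N, DMAP (10 mol%), CH2Cl2, 0 °C → rt
Reagents that add atoms: tigloyl chloride C/C=C(\C)C(Cl)=O
Why: DMAP-catalysed acylation of the only hydroxyl group; no stereocentre is touched.

Step 12
Reactants: 17 8α-tigloyloxy α-methylene lactone
Product: 18 13-acetoxy-11βH lactone
Conditions: AcOH (10 equiv), Bu4NOAc (20 mol%, present as Bu4N[H(OAc)2]), MeCN, 40 °C
Reagents that add atoms: acetic acid CC(=O)O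
Why: Proposed new method: hydrogen-diacetate-catalysed conjugate hydroacetoxylation of an α-methylene-γ-butyrolactone, in which the weakly solvated acetate adds reversibly to the s-cis-locked exocyclic enoate (C13–O bond) and the lactone enolate is protonated at C11 by AcOH, regenerating acetate; the acidic buffer suppresses the E1cB retro-reaction and the reversible addition/protonation funnels to the more stable 11βH epimer with C13 trans to the C7–C8 bond, and the hindered tiglate and the epoxide do not react under these conditions; the closest known reactions are base- or phosphine-catalysed oxa-Michael hydration and hydroalkoxylation of acrylates and the amine, thiol and alkoxide conjugate additions to α-methylene lactones.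

Step 13
Reactants: 18 13-acetoxy-11βH lactone
Product: 19 10α-hydroxy-1-ketone
Conditions: RuCl3 (2 mol%), KHSO5 (as 2KHSO5·KHSO4·K2SO4), NaHCO3, EtOAc/MeCN/H2O, 0 °C → rt, 10 min
Reagents that add atoms: potassium peroxymonosulfate [K+].[O-]S(=O)(=O)OO
Why: Ruthenium tetroxide-catalysed ketohydroxylation, in which RuO4 adds [3+2] to the only electron-rich alkene from its exposed outer face (oxygen α at C10, C14 β, as in peripheral oxidations of 1(10)E-germacranolides) and the ruthenate ester is oxidised at the secondary C1–O to the ketone; the conjugated tiglate is far less reactive.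

Step 14
Reactants: 19 10α-hydroxy-1-ketone
Product: 20 CNP0305680.1
Conditions: Ac2O, DMAP (20 mol%), pyridine, 40 °C
Reagents that add atoms: acetic anhydride CC(=O)OC(C)=O
Why: DMAP-catalysed acyl transfer acetylates the tertiary α-ketol hydroxyl under weakly basic conditions that do not eliminate the 13-acetate; no stereocentre is changed.

**Compound list**
1 | nerol, (2Z)-3,7-dimethylocta-2,6-dien-1-ol | CC(C)=CCC/C(C)=C\CO | starting material
2 | [(2S,3R)-3-methyl-3-(4-methylpent-3-en-1-yl)oxiran-2-yl]methanol | CC(C)=CCC[C@@]1(C)O[C@H]1CO | intermediate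
3 | (2E)-5-[(2R,3S)-3-(hydroxymethyl)-2-methyloxiran-2-yl]-2-methylpent-2-en-1-ol | OC/C(C)=C/CC[C@@]1(C)O[C@H]1CO | intermediate
4 | [(2S,3R)-3-[(3E)-5-bromo-4-methylpent-3-en-1-yl]-3-methyloxiran-2-yl]methanol | BrC/C(C)=C/CC[C@@]1(C)O[C@H]1CO | intermediate
5 | SAMP, (S)-1-amino-2-(methoxymethyl)pyrrolidine | COC[C@@H]1CCCN1N | starting material
6 | (tert-butyldimethylsilyloxy)acetaldehyde | CC(C)(C)[Si](C)(C)OCC=O | starting material
7 | (E)-SAMP hydrazone of 6 | COC[C@@H]1CCCN1/N=C/CO[Si](C)(C)C(C)(C)C | intermediate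
8 | SAMP hydrazone of aldehyde 9, (S) at C8 | COC[C@@H]1CCCN1/N=C/[C@@H](O[Si](C)(C)C(C)(C)C)C/C(C)=C/CC[C@@]2(C)O[C@H]2CO | intermediate
9 | (2S,4E)-2-(tert-butyldimethylsilyloxy)-7-[(2R,3S)-3-(hydroxymethyl)-2-methyloxiran-2-yl]-4-methylhept-4-enal | O=C[C@@H](O[Si](C)(C)C(C)(C)C)C/C(C)=C/CC[C@@]1(C)O[C@H]1CO | intermediate
10 | methyl acrylate | C=CC(=O)OC | starting material
11 | methyl (4S,6E)-4-(tert-butyldimethylsilyloxy)-3-hydroxy-9-[(2R,3S)-3-(hydroxymethyl)-2-methyloxiran-2-yl]-6-methyl-2-methylidenenon-6-enoate, mixture at C3 | COC(=O)C(=C)C(O)[C@@H](O[Si](C)(C)C(C)(C)C)C/C(C)=C/CC[C@@]1(C)O[C@H]1CO | intermediate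
12 | methyl (2Z,4S,6E)-2-(bromomethyl)-4-(tert-butyldimethylsilyloxy)-9-[(2R,3S)-3-(hydroxymethyl)-2-methyloxiran-2-yl]-6-methylnona-2,6-dienoate | COC(=O)/C(CBr)=C/[C@@H](O[Si](C)(C)C(C)(C)C)C/C(C)=C/CC[C@@]1(C)O[C@H]1CO | intermediate
13 | methyl (2Z,4S,6E)-2-(bromomethyl)-4-(tert-butyldimethylsilyloxy)-9-[(2R,3R)-3-formyl-2-methyloxiran-2-yl]-6-methylnona-2,6-dienoate | COC(=O)/C(CBr)=C/[C@@H](O[Si](C)(C)C(C)(C)C)C/C(C)=C/CC[C@@]1(C)O[C@H]1C=O | intermediate
14 | methyl 8α-(tert-butyldimethylsilyloxy)-4α,5α-epoxy-6α-hydroxygermacra-1(10)E,11(13)-dien-12-oate (seco hydroxy ester, formed as its chromium alkoxide) | CC(C)(C)[Si](C)(C)O[C@H]1C/C(C)=C/CC[C@@]2(C)O[C@H]2[C@@H](O)[C@@H]1C(=C)C(=O)OC | intermediate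
15 | 8α-(tert-butyldimethylsilyloxy)-4α,5α-epoxygermacra-1(10)E,11(13)-dien-12,6α-olide | CC(C)(C)[Si](C)(C)O[C@H]1C/C(C)=C/CC[C@@]2(C)O[C@H]2[C@H]2OC(=O)C(=C)[C@@H]21 | intermediate
16 | 4α,5α-epoxy-8α-hydroxygermacra-1(10)E,11(13)-dien-12,6α-olide | O[C@H]1C/C(C)=C/CC[C@@]2(C)O[C@H]2[C@H]2OC(=O)C(=C)[C@@H]21 | intermediate
17 | 4α,5α-epoxy-8α-tigloyloxygermacra-1(10)E,11(13)-dien-12,6α-olide | C/C=C(\C)C(=O)O[C@H]1C/C(C)=C/CC[C@@]2(C)O[C@H]2[C@H]2OC(=O)C(=C)[C@@H]21 | intermediate
18 | 13-acetoxy-4α,5α-epoxy-8α-tigloyloxy-11βH-germacr-1(10)E-en-12,6α-olide | C/C=C(\C)C(=O)O[C@H]1C/C(C)=C/CC[C@@]2(C)O[C@H]2[C@H]2OC(=O)[C@@H](COC(C)=O)[C@@H]21 | intermediate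
19 | 13-acetoxy-4α,5α-epoxy-10α-hydroxy-1-oxo-8α-tigloyloxy-11βH-germacran-12,6α-olide | C/C=C(\C)C(=O)O[C@H]1C[C@@](C)(O)C(=O)CC[C@@]2(C)O[C@H]2[C@H]2OC(=O)[C@@H](COC(C)=O)[C@@H]21 | intermediate
20 | CNP0305680.1, 10α,13-diacetoxy-4α,5α-epoxy-1-oxo-8α-tigloyloxy-11βH-germacran-12,6α-olide | C/C=C(\C)C(=O)O[C@H]1C[C@@](C)(OC(C)=O)C(=O)CC[C@@]2(C)O[C@H]2[C@H]2OC(=O)[C@@H](COC(C)=O)[C@@H]21 | target

**Step count and risks**
Total: 14 steps. Longest linear sequence: 13 steps from nerol (steps 1–3 and 5–14); step 4 is a one-step side branch.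

Most likely to fail:

1. Step 10 (chromium macrocyclisation). Risks are oligomerisation at the ten-membered ring closure and a mismatch between the Felkin, A(1,3) and ring-strain preferences, giving the wrong C6/C7 pair. The fallback sets out from 11 and comes back at 16. Bu4NF (THF, 0 °C) removes the silyl group of 11 and the C8 alkoxide closes onto the ester to give the 7-hydroxy-11(13)-methylene 8,12-lactone F1. NBS/Me2S (SN2′) turns its allylic alcohol into the 3-(bromomethyl)butenolide F2, and Dess–Martin oxidation gives the epoxy aldehyde butenolide F3. In F3 the C8–O bond lies in the plane of the butenolide π system, so the allylmetal cannot eliminate and is attacked only anti to the C9 chain. CrCl2 closure under high dilution gives the 6α-hydroxy-8α,12-olide F4, and DBU-catalysed translactonisation to the 6α,12-trans-lactone gives 16; the direction of that equilibrium is assumed from natural 8α-oxygenated 6α,12-olides and would need checking.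

2. Step 12 (new hydroacetoxylation). Risks are an unfavourable equilibrium, slow acetate addition, or acetolysis of the epoxide. The fallback uses known chemistry, sets out from 17 and comes back at 18. Phosphine-catalysed oxa-Michael hydration (PMe3 10 mol%, H2O, MeCN, rt) gives the 13-hydroxy-11βH lactone F5 (C11 equilibrated to the same epimer), and Ac2O/pyridine acetylates the primary alcohol to give 18.

3. Step 13 (ketohydroxylation). Risks are over-oxidation (cleavage of the α-ketol) and incomplete face selectivity at C10. The fallback sets out from 18 and comes back at 19. OsO4 (2 mol%) with N-methylmorpholine N-oxide in acetone/H2O dihydroxylates only the isolated trisubstituted alkene from its outer face to give the 1β,10α-diol F6. SO3·pyridine/DMSO/iPr2NEt then oxidises only the secondary C1 hydroxyl to give 19.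

Further compounds
F1 | step 10 | (5S)-4-hydroxy-5-[(2E)-5-[(2R,3S)-3-(hydroxymethyl)-2-methyloxiran-2-yl]-2-methylpent-2-en-1-yl]-3-methylidenedihydrofuran-2(3H)-one, mixture at C4 | C=C1C(O)[C@H](C/C(C)=C/CC[C@@]2(C)O[C@H]2CO)OC1=O
F2 | step 10 | (5S)-3-(bromomethyl)-5-[(2E)-5-[(2R,3S)-3-(hydroxymethyl)-2-methyloxiran-2-yl]-2-methylpent-2-en-1-yl]furan-2(5H)-one | BrCC1=C[C@H](C/C(C)=C/CC[C@@]2(C)O[C@H]2CO)OC1=O
F3 | step 10 | (5S)-3-(bromomethyl)-5-[(2E)-5-[(2R,3R)-3-formyl-2-methyloxiran-2-yl]-2-methylpent-2-en-1-yl]furan-2(5H)-one | BrCC1=C[C@H](C/C(C)=C/CC[C@@]2(C)O[C@H]2C=O)OC1=O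
F4 | step 10 | 4α,5α-epoxy-6α-hydroxygermacra-1(10)E,11(13)-dien-12,8α-olide | O=C1O[C@H]2C/C(C)=C/CC[C@@]3(C)O[C@H]3[C@@H](O)[C@@H]2C1=C
F5 | step 12 | 4α,5α-epoxy-13-hydroxy-8α-tigloyloxy-11βH-germacr-1(10)E-en-12,6α-olide | C/C=C(\C)C(=O)O[C@H]1C/C(C)=C/CC[C@@]2(C)O[C@H]2[C@H]2OC(=O)[C@@H](CO)[C@@H]21
F6 | step 13 | 13-acetoxy-4α,5α-epoxy-1β,10α-dihydroxy-8α-tigloyloxy-11βH-germacran-12,6α-olide | C/C=C(\C)C(=O)O[C@H]1C[C@@](C)(O)[C@H](O)CC[C@@]2(C)O[C@H]2[C@H]2OC(=O)[C@@H](COC(C)=O)[C@@H]21
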